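## Retrosynthetic overview

1. Numbering: ring B is C1(=O), C2 (side chain), C3-H, C4(=O), C4a, C8a; ring A is C4a, C5(OH), C6, C7, C8(OH), C8a. Ring B is opened by a retro-6π/retro-4π sequence to the 4-hydroxy-4-(1,4-benzoquinon-2-yl)cyclobutenone 15, an isomer of the target. The four-membered ring supplies C1 to C4 and the quinone C=C bond supplies C4a/C8a.
2. Enabling feature: the peri pairs O4-H···O5 and O1···H-O8 make "hydroquinone ring B fused to quinone ring A" a tautomer of the drawn form, so a hydroquinone-forming ring expansion onto a quinone gives the target without redox change or phenol protection. Ring A has equal oxygen at C5/C8 and hydrogen at C6/C7, so C1 and C4 are equivalent and no regiocontrol is needed.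
3. 15 comes from oxidative demethylation of the still monocyclic arene in 14. 14 comes from 2,5-dimethoxyphenyllithium 13 and cyclobutenedione 11.
4. 11 comes from double carbonylation of the terminal alkyne 9. The single stereocentre comes from asymmetric transfer hydrogenation of ynone 6.
5. Ring order: ring A is bought as arene 12, the four-membered ring is made in step 6, and ring B closes last in step 9.

Key step: step 9

Remark: 14 and 15 are drawn as the regioisomer from attack at the ring carbonyl next to the ring CH, without configuration at the new carbinol carbon; every regio- and stereoisomer of this adduct leads to the same product in step 9, and 18 is written in the tautomer of the given SMILES.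

## Route

Step 1
Reactants: 1 4-methylpent-3-enoic acid
Product: 3 N-methoxy-N,4-dimethylpent-3-enamide, via acyl imidazole 2 (not isolated)
Conditions: 1,1'-carbonyldiimidazole, CH2Cl2, 0 °C to rt; then MeNH(OMe)·HCl, rt
Reagents that add atoms: N,O-dimethylhydroxylamine hydrochloride, CNOC.Cl; 1,1'-carbonyldiimidazole, O=C(n1ccnc1)n1ccnc1 (imidazolyl group of 2 only)
Why: Weinreb amide formation by way of the acyl imidazole runs under near-neutral conditions that should keep the β,γ-double bond out of conjugation.

Step 2
Reactants: 3 N-methoxy-N,4-dimethylpent-3-enamide; 4 trimethylsilylacetylene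
Product: 6 6-methyl-1-(trimethylsilyl)hept-5-en-1-yn-3-one, via lithium trimethylsilylacetylide 5 (not isolated)
Conditions: 4, n-BuLi, THF, −78 °C; then 3, −78 to −20 °C; cold 1 M aq. HCl
Reagents that add atoms: n-butyllithium, [Li]CCCC (lithium of 5 only)
Why: In this Weinreb ketone synthesis the chelated tetrahedral adduct should hold until the cold acidic quench, which prevents over-addition and base-induced migration of the double bond into conjugation.

Step 3
Reactants: 6 6-methyl-1-(trimethylsilyl)hept-5-en-1-yn-3-one
Product: 7 (S)-6-methyl-1-(trimethylsilyl)hept-5-en-1-yn-3-ol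
Conditions: Ru[(S,S)-TsDPEN](p-cymene) (1 mol %), i-PrOH, rt
Reagents that add atoms: none
Why: In the Noyori asymmetric transfer hydrogenation of an α,β-acetylenic ketone the (S,S)-catalyst places the alkynyl group where an aryl group would sit and delivers hydride to the face that gives the (S)-carbinol, under base-free conditions that spare alkyne, alkene and the acidic CH2.

Step 4
Reactants: 7 (S)-6-methyl-1-(trimethylsilyl)hept-5-en-1-yn-3-ol
Product: 8 (S)-6-methylhept-5-en-1-yn-3-ol
Conditions: K2CO3 (cat.), MeOH, 0 °C to rt
Reagents that add atoms: none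
Why: Carbonate-catalysed methanolysis of the alkynyl C-Si bond is fast and touches neither the carbinol centre nor the alkene.

Step 5
Reactants: 8 (S)-6-methylhept-5-en-1-yn-3-ol
Product: 9 (S)-6-methylhept-5-en-1-yn-3-yl 2-methylpropanoate
Conditions: (i-PrCO)2O, Et3N, DMAP (cat.), CH2Cl2, 0 °C to rt
Reagents that add atoms: isobutyric anhydride, CC(C)C(=O)OC(=O)C(C)C
Why: DMAP-catalysed acylation takes place at oxygen with retention at carbon and installs the ester of the target before any sensitive ring exists.

Step 6
Reactants: 9 (S)-6-methylhept-5-en-1-yn-3-yl 2-methylpropanoate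
Product: 11 (S)-1-(3,4-dioxocyclobut-1-en-1-yl)-4-methylpent-3-en-1-yl 2-methylpropanoate, via tetracarbonyl ferracyclopentenedione 10 (not isolated)
Conditions: Fe(CO)5, Me3NO, THF, −20 to 65 °C; then CuCl2·2H2O, acetone, rt
Reagents that add atoms: iron pentacarbonyl, O=C=[Fe](=C=O)(=C=O)(=C=O)=C=O
Why: This is the known double carbonylation of terminal alkynes by unsaturated zerovalent iron carbonyl, in which amine-oxide decarbonylation frees a site for the alkyne, two CO insertions give the maleoyl-type ferracycle 10, and oxidation by divalent copper triggers reductive elimination of the two acyl carbons to the cyclobutenedione, while the trisubstituted alkene binds iron poorly and the stereocentre is not involved.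

Step 7
Reactants: 11 (S)-1-(3,4-dioxocyclobut-1-en-1-yl)-4-methylpent-3-en-1-yl 2-methylpropanoate; 12 2-bromo-1,4-dimethoxybenzene
Product: 14 (1S)-1-[3-(2,5-dimethoxyphenyl)-3-hydroxy-4-oxocyclobut-1-en-1-yl]-4-methylpent-3-en-1-yl 2-methylpropanoate, via 2,5-dimethoxyphenyllithium 13 (not isolated)
Conditions: 12, n-BuLi (1.0 equiv), THF, −78 °C; then added to 11, THF, −78 °C; AcOH, −78 °C
Reagents that add atoms: n-butyllithium, [Li]CCCC (lithium of 13 only)
Why: In the 1,2-addition of an aryllithium to a cyclobutenedione, the standard entry to Moore substrates, the strained dione carbonyls should react at −78 °C far faster than the hindered isobutyrate, attack is expected at the less hindered carbonyl next to the ring CH, and neither this regiochemistry nor the configuration of the new carbinol carbon matters because both are erased in step 9.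

Step 8
Reactants: 14 (1S)-1-[3-(2,5-dimethoxyphenyl)-3-hydroxy-4-oxocyclobut-1-en-1-yl]-4-methylpent-3-en-1-yl 2-methylpropanoate
Product: 15 (1S)-1-[3-(3,6-dioxocyclohexa-1,4-dien-1-yl)-3-hydroxy-4-oxocyclobut-1-en-1-yl]-4-methylpent-3-en-1-yl 2-methylpropanoate
Conditions: (NH4)2Ce(NO3)6, MeCN–H2O, 0 °C, short contact
Reagents that add atoms: water, O
Why: In the oxidative demethylation of a 1,4-dimethoxyarene by tetravalent cerium the electron-rich monocyclic arene is by far the most oxidisable site, so both methyl ethers are removed here, where this is easy, instead of from a naphthazarin dimethyl ether, and prenyl-type alkenes, esters and the enone should survive short exposure at 0 °C.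

Step 9
Reactants: 15 (1S)-1-[3-(3,6-dioxocyclohexa-1,4-dien-1-yl)-3-hydroxy-4-oxocyclobut-1-en-1-yl]-4-methylpent-3-en-1-yl 2-methylpropanoate
Product: 18 isobutyryl alkannin, via dienylketene 16 (not isolated), via ring-fusion keto tautomer 17 (not isolated)
Conditions: PhMe (0.01 M, degassed), 100 °C, dark
Reagents that add atoms: none
Why: Heat opens the cyclobutenone of 15 by conrotatory 4π cleavage of the bond between the carbinol carbon and the carbonyl carbon, the hydroxyl donor rotating outward so that the quinonyl group turns inward and lies next to the ketene carbon in 16. Disrotatory 6π electrocyclisation of the ketene C=C, the enol C=C and the C2=C3 bond of the benzoquinone then closes ring B by bond formation between the ketene carbon and quinone C3, a two-atom expansion of the four-membered ring that gives 17. Enolisation of the doubly activated ring-fusion C-H of 17 and a proton shift within the peri hydrogen bridges give 18 without change of oxidation level and without any reagent. The closest known reaction type is the Moore rearrangement of 4-alkenyl- and 4-aryl-4-hydroxycyclobutenones to hydroquinones, which also tolerates alkene partners that belong to an electron-poor cyclic enone. No stereocentre is formed: the ring carbinol centre is erased, and the side-chain centre lies outside the pericyclic array and meets neither acid nor base, so it is retained. The step needs outward rotation of OH and closure at carbon instead of lactonisation, both secured by the donor oxygen on the breaking bond, and it needs no regiocontrol because the equal substitution of ring A lets both regioisomeric adducts and both carbinol epimers converge on 18.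

## Compound list

1 | 4-methylpent-3-enoic acid | CC(C)=CCC(=O)O | starting material
2 | 1-(1H-imidazol-1-yl)-4-methylpent-3-en-1-one | CC(C)=CCC(=O)n1ccnc1 | intermediate
3 | N-methoxy-N,4-dimethylpent-3-enamide | CC(C)=CCC(=O)N(C)OC | intermediate
4 | trimethylsilylacetylene | C#C[Si](C)(C)C | starting material
5 | lithium trimethylsilylacetylide | [Li]C#C[Si](C)(C)C | intermediate
6 | 6-methyl-1-(trimethylsilyl)hept-5-en-1-yn-3-one | CC(C)=CCC(=O)C#C[Si](C)(C)C | intermediate
7 | (S)-6-methyl-1-(trimethylsilyl)hept-5-en-1-yn-3-ol | CC(C)=CC[C@H](O)C#C[Si](C)(C)C | intermediate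
8 | (S)-6-methylhept-5-en-1-yn-3-ol | CC(C)=CC[C@H](O)C#C | intermediate
9 | (S)-6-methylhept-5-en-1-yn-3-yl 2-methylpropanoate | CC(C)=CC[C@H](OC(=O)C(C)C)C#C | intermediate
10 | tetracarbonyl ferracyclopent-3-ene-2,5-dione bearing the (S) side chain at C3 | CC(C)=CC[C@H](OC(=O)C(C)C)C1=CC(=O)[Fe](=C=O)(=C=O)(=C=O)(=C=O)C1=O | intermediate
11 | (S)-1-(3,4-dioxocyclobut-1-en-1-yl)-4-methylpent-3-en-1-yl 2-methylpropanoate | CC(C)=CC[C@H](OC(=O)C(C)C)C1=CC(=O)C1=O | intermediate
12 | 2-bromo-1,4-dimethoxybenzene | COc1ccc(OC)c(Br)c1 | starting material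
13 | 2,5-dimethoxyphenyllithium | COc1ccc(OC)c([Li])c1 | intermediate
14 | (1S)-1-[3-(2,5-dimethoxyphenyl)-3-hydroxy-4-oxocyclobut-1-en-1-yl]-4-methylpent-3-en-1-yl 2-methylpropanoate (both epimers at the ring carbinol) | CC(C)=CC[C@H](OC(=O)C(C)C)C1=CC(O)(c2cc(OC)ccc2OC)C1=O | intermediate
15 | (1S)-1-[3-(3,6-dioxocyclohexa-1,4-dien-1-yl)-3-hydroxy-4-oxocyclobut-1-en-1-yl]-4-methylpent-3-en-1-yl 2-methylpropanoate (both epimers at the ring carbinol) | CC(C)=CC[C@H](OC(=O)C(C)C)C1=CC(O)(C2=CC(=O)C=CC2=O)C1=O | intermediate
16 | dienylketene, quinonyl group cis to the ketene-bearing carbon | CC(C)=CC[C@H](OC(=O)C(C)C)C(=C=O)/C=C(/O)C1=CC(=O)C=CC1=O | intermediate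
17 | ring-fusion keto tautomer (8a-H) of the target | CC(C)=CC[C@H](OC(=O)C(C)C)C1=CC(O)=C2C(=O)C=CC(=O)C2C1=O | intermediate
18 | isobutyryl alkannin, (S)-1-(5,8-dihydroxy-1,4-dioxo-1,4-dihydronaphthalen-2-yl)-4-methylpent-3-en-1-yl 2-methylpropanoate | CC(C)=CC[C@H](OC(=O)C(C)C)C1=CC(=O)c2c(O)ccc(O)c2C1=O | target

## Step count and risks

Total step count: 9. Longest linear sequence: 9 (1 to 18).

**Step 9.**
- What may go wrong: the heat-sensitive product may oligomerise at the temperature that the four-membered ring needs to open, or the ketene may close slowly onto the electron-poor quinone double bond and be diverted to other addition pathways.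
- Fallback, from 14 back to 18: the ring expansion is run one stage earlier, on the arene. Compound 14 is heated in p-xylene at 138 °C, a classical Moore rearrangement onto the free ortho position of the dimethoxyphenyl ring. This gives the hydroquinone (S)-1-(1,4-dihydroxy-5,8-dimethoxynaphthalen-2-yl)-4-methylpent-3-en-1-yl 2-methylpropanoate F1. Ag2O in the same flask oxidises it at once to (S)-1-(5,8-dimethoxy-1,4-dioxo-1,4-dihydronaphthalen-2-yl)-4-methylpent-3-en-1-yl 2-methylpropanoate F2. Oxidative demethylation with AgO and HNO3 in acetone gives the diquinone (S)-4-methyl-1-(1,4,5,8-tetraoxo-1,4,5,8-tetrahydronaphthalen-2-yl)pent-3-en-1-yl 2-methylpropanoate F3. Brief reductive work-up with one equivalent of aqueous Na2S2O4 returns it to 18.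

**Step 6.**
- What may go wrong: low-valent iron may attack the propargylic C-O bond, with loss of the ester or erosion of configuration. The enyne may also bind iron unproductively and the conversion may stay low.
- Fallback, from 12 and 9 back to 18: the other four-membered ring is expanded.
  - NaNH2-induced elimination of 12 in the presence of 1,1-dimethoxyethene (aryne [2+2] cycloaddition, THF, reflux) gives 2,5,7,7-tetramethoxybicyclo[4.2.0]octa-1,3,5-triene F4.
  - Aqueous HCl in THF hydrolyses it to 2,5-dimethoxybicyclo[4.2.0]octa-1,3,5-trien-7-one F5.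
  - Geminal bromination (NBS, 2 equiv, radical initiation) gives 8,8-dibromo-2,5-dimethoxybicyclo[4.2.0]octa-1,3,5-trien-7-one F6, and aqueous H2SO4 gives 2,5-dimethoxybicyclo[4.2.0]octa-1,3,5-triene-7,8-dione F7.
  - Monovalent cobalt in ClCo(PPh3)3 inserts into the bond between the two carbonyl carbons to give chlorobis(triphenylphosphine)(3,6-dimethoxyphthaloyl)cobalt F8.
  - With AgBF4 and alkyne 9 in MeCN at 80 °C, F8 takes up the alkyne and releases by reductive elimination the quinone already named above, F2. The symmetric dione allows only one regioisomer.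
  - F2 is carried to 18 as in the fallback to step 9.

**Step 8.**
- What may go wrong: the strained benzylic C-C bond may fragment from the arene radical cation, or the freshly formed quinone may be over-oxidised.
- Fallback, from 12 and 11 back to 15: the oxidation is done electrochemically on the simple arene before the coupling, so that no chemical oxidant meets the cyclobutenol. Anodic oxidation of 12 (Pt anode, KOH, MeOH, 0 °C) gives 2-bromo-3,3,6,6-tetramethoxycyclohexa-1,4-diene F9. Bromine-lithium exchange (n-BuLi, THF, −78 °C) gives 2-lithio-3,3,6,6-tetramethoxycyclohexa-1,4-diene F10. Addition to 11 at −78 °C gives (1S)-1-[3-hydroxy-4-oxo-3-(3,3,6,6-tetramethoxycyclohexa-1,4-dien-1-yl)cyclobut-1-en-1-yl]-4-methylpent-3-en-1-yl 2-methylpropanoate F11. Both ketals are hydrolysed completely (aq. HCl, THF, rt) before any heating, which gives 15.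

## Further compounds

F1 | step 9 | (S)-1-(1,4-dihydroxy-5,8-dimethoxynaphthalen-2-yl)-4-methylpent-3-en-1-yl 2-methylpropanoate | CC(C)=CC[C@H](OC(=O)C(C)C)c1cc(O)c2c(OC)ccc(OC)c2c1O
F2 | step 9 | (S)-1-(5,8-dimethoxy-1,4-dioxo-1,4-dihydronaphthalen-2-yl)-4-methylpent-3-en-1-yl 2-methylpropanoate | CC(C)=CC[C@H](OC(=O)C(C)C)C1=CC(=O)c2c(OC)ccc(OC)c2C1=O
F3 | step 9 | (S)-4-methyl-1-(1,4,5,8-tetraoxo-1,4,5,8-tetrahydronaphthalen-2-yl)pent-3-en-1-yl 2-methylpropanoate | CC(C)=CC[C@H](OC(=O)C(C)C)C1=CC(=O)C2=C(C1=O)C(=O)C=CC2=O
F4 | step 6 | 2,5,7,7-tetramethoxybicyclo[4.2.0]octa-1,3,5-triene | COc1ccc(OC)c2c1CC2(OC)OC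
F5 | step 6 | 2,5-dimethoxybicyclo[4.2.0]octa-1,3,5-trien-7-one | COc1ccc(OC)c2c1CC2=O
F6 | step 6 | 8,8-dibromo-2,5-dimethoxybicyclo[4.2.0]octa-1,3,5-trien-7-one | COc1ccc(OC)c2c1C(Br)(Br)C2=O
F7 | step 6 | 2,5-dimethoxybicyclo[4.2.0]octa-1,3,5-triene-7,8-dione | COc1ccc(OC)c2c1C(=O)C2=O
F8 | step 6 | chlorobis(triphenylphosphine)(3,6-dimethoxyphthaloyl)cobalt | COc1ccc(OC)c2c1C(=O)[Co-2](Cl)([P+](c1ccccc1)(c1ccccc1)c1ccccc1)([P+](c1ccccc1)(c1ccccc1)c1ccccc1)C2=O
F9 | step 8 | 2-bromo-3,3,6,6-tetramethoxycyclohexa-1,4-diene | COC1(OC)C=CC(OC)(OC)C(Br)=C1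
F10 | step 8 | 2-lithio-3,3,6,6-tetramethoxycyclohexa-1,4-diene | COC1(OC)C=CC(OC)(OC)C([Li])=C1
F11 | step 8 | (1S)-1-[3-hydroxy-4-oxo-3-(3,3,6,6-tetramethoxycyclohexa-1,4-dien-1-yl)cyclobut-1-en-1-yl]-4-methylpent-3-en-1-yl 2-methylpropanoate | CC(C)=CC[C@H](OC(=O)C(C)C)C1=CC(O)(C2=CC(OC)(OC)C=CC2(OC)OC)C1=O
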